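Time sorts this flask into rungs, and on each rung the question is how much Z stands beside D while D is being lost.

| flask | D | Z | remark | time |
|---|---|---|---|---|
| elm | 0.065 M | 0.039 M | run made earlier |  |
| maple | 0.033 M | 0.039 M | run made earlier |  |
| birch | 0.13 M | 0.039 M | run made earlier |  |
| cedar | 0.065 M | 0.078 M | run made earlier |  |
| amber | 0.065 M | 0.0390 M | a single well-mixed tank run continuously and read at steady state, 75.0 h in it on average |  |
| teal | 0.065 M | 0.0390 M (fed, over 20.0 h) | a stirred flask in which Z is dosed at a steady rate over 20.0 h without added volume, worked up at 25 h | 25 h |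
| blue | 0.065 M | 0.0390 M | one stirred flow tank at steady state, fed with the mixture as stated, mean residence time 25 h |  |
| grey | 0.065 M | 0.0390 M | everything together in a closed stirred flask, run for 25 h | 25 h |

- elm (time / h: G / %, X / %, D / %): 4.00: 3, 5, 45; 8.00: 6, 4, 24; 10.0: 4, 7, 20; 15.0: 8, 10, 11; 20.0: 9, 12, 5; 25.0: 12, 10, 4
- maple (time / h: G / %, X / %, D / %): 4.00: 1, 0, 48; 8.00: 5, 3, 26; 10.0: 8, 4, 19; 15.0: 12, 6, 12; 20.0: 16, 4, 4; 25.0: 20, 7, 7
- birch (time / h: G / %, X / %, D / %): 1.33: 0, 1, 67; 4.00: 2, 3, 42; 8.00: 2, 10, 23; 10.0: 0, 15, 16; 15.0: 2, 12, 10; 20.0: 5, 19, 6; 25.0: 5, 16, 7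
- cedar (time / h: G / %, X / %, D / %): 2.00: 3, 2, 56; 4.00: 8, 2, 32; 8.00: 13, 3, 15; 12.0: 20, 6, 7; 25.0: 31, 4, 4

(readings scatter by 1.5 percentage points)

- the set-up with the highest share of G in all that became G or X, at the outlet or at the end ("none" if the first two lie within 2 percentage points) (amber / teal / blue / grey / none)
- share of G in all that became G or X, at the outlet or at the end, amber
- share of G in all that became G or X, at the outlet or at the end, teal
- share of G in all that became G or X, at the outlet or at the end, blue
- share of G in all that became G or X, at the outlet or at the end, grey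

- percent here means D units held: one X counts as two
- the stated concentrations are those of everything mixed, before any reaction; amounts are the same in each set-up
- the feed brings no volume worth counting
- the earlier runs were made in a closed, stirred flask

On the fastest rung the elm run gives D a half-life of about 4.31 h, read from the 20% left at 10.0 h. At 4.00 h that run shows G 3% and X 5% beside D 45%, so 47.0% of the charge sits in forms not read. The next rung is the dosing time of 20.0 h, longer than that half-life, so teal has received 21.5% of its Z at the elm half-life. At 25 h the elm run reads D 4%, with G and X at 12% and 10%. The slowest rung is amber's mean 75.0 h, but a tank works at its outlet levels rather than at the charge.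

The ladder therefore asks for the ratio of G to X at 25 h, a selectivity factor, and logarithms make it plain. From 0.039 M to 0.078 M of Z, elm to cedar, the ratio reads 1.20 and then 7.75. That gives the Z power 2.69, the powers of ten gained in the ratio per power of ten of Z at fixed D and time; it is a reading, leaning on cedar's X of 4% with its scatter of 1.5 percentage points. Between maple and birch the ratio falls with D at a power of 1.61 at fixed Z. Grey is the elm recipe, so its share reads about 54.5%. Teal, short of Z while D goes, lies below that in this reckoning, while the runs give no outlet levels of D and Z for the tanks, so this reckoning sets no figure on amber or blue. This reckoning thus ranks grey above teal, whereas the forecast put amber first at 76%, with teal 30%, blue 52% and grey 52%, citing “long residence time and little D”.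

    D + L → X (k = 0.0140 /M/min)
    Z + L ⇌ Q (K = 65.0 /M, k = 0.00820 /M/min)
    D + Z ⇌ E (K = 760 /M, k = 0.0490 /M/min)
    Z + E → G (k = 0.0220 /M/min)
    D → L (k = 0.00120 /min)
    2 D → J (k = 0.00740 /M/min)

The flask gives grey first: grey 48.3%, blue 33.2%, amber 32.1%, teal 22.8%. Amber's tank holds Z at 0.0116 M, which is 29.9% of the charge, with D at 9.65%. Grey's share means a ratio of 0.934, and the Z power carries that to the same flask with 0.098 M of Z as 11.1, a share of 91.7%; that neighbouring flask gives 91.5%.

The numbers in the tables come from a simulation for an exercise, and the scatter is random.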